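**Strategy.** The heterocycle of the isoflavan (ring C: O1, C2, C3, C4, C4a, C8a) is disconnected at C3–C4 and O1–C2. This exposes the O1–C8a–C4a–C4 edge as a latent ortho-quinone methide of ring A and shows that C3, the only stereocentre, is the α-carbon of the arylacetic acid that carries ring B and its fused chromene. A chiral isothiourea unites both pieces in one operation, forming both bonds, ring C as a dihydrocoumarin and the C3 configuration. The precursors are a 2-(tosylmethyl)phenol bearing the 3,5-dimethoxy-4-prenyl pattern and the silyl-protected chromenylacetic acid; lactone reduction and Mitsunobu closure then turn the carbonyl into the C2 methylene.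

Key step: step 10

Assumption: the sense of induction follows the accepted model for isothiourea-bound enolates (electrophile anti to the phenyl group beside the acylated nitrogen), which predicts the (3R) lactone from (2S,3R)-HyperBTM, that is (2S,3R)-3-isopropyl-2-phenyl-3,4-dihydro-2H-benzo[4,5]thiazolo[3,2-a]pyrimidine; the (2R,3S) catalyst would be taken should the sense prove to be the reverse.

Notation: prenyl = 3-methylbut-2-enyl; TIPS = triisopropylsilyl; locants O1 to C8a are those of the chroman core of the target.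

**Ring A branch**

Step 1
Reactants: 1 3,5-dimethoxyphenol
Product: 2 (3,5-dimethoxyphenoxy)triisopropylsilane
Conditions: TIPSCl, imidazole, DMF, rt
Reagents that add atoms: triisopropylsilyl chloride, CC(C)[Si](Cl)(C(C)C)C(C)C
Why: Imidazole-promoted silylation of the phenol (silyl ether protection) gives a bulky, non-directing ether that tolerates n-BuLi and shields both positions next to it.

Step 2
Reactants: 2 (3,5-dimethoxyphenoxy)triisopropylsilane; 3 prenyl bromide
Product: 5 [3,5-dimethoxy-4-(3-methylbut-2-enyl)phenoxy]triisopropylsilane, via aryllithium 4 (not isolated)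
Conditions: n-BuLi, THF, 0 °C to rt; then CuBr·SMe2 (10 mol%), 3, −78 °C to 0 °C
Reagents that add atoms: none
Why: Directed ortho-lithiation should occur at C4, the position flanked by both methoxy groups and remote from the bulky silyl ether, and the aryllithium is then alkylated at the primary carbon of prenyl bromide under copper catalysis (SN2 allylation).

Step 3
Reactants: 5 [3,5-dimethoxy-4-(3-methylbut-2-enyl)phenoxy]triisopropylsilane
Product: 6 3,5-dimethoxy-4-(3-methylbut-2-enyl)phenol
Conditions: Bu4NF, AcOH, THF, 0 °C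
Reagents that add atoms: none
Why: Fluoride desilylation cleaves the aryl silyl ether, the acetic acid buffer keeps the electron-rich phenoxide from side reactions, and the prenyl group is inert.

Step 4
Reactants: 6 3,5-dimethoxy-4-(3-methylbut-2-enyl)phenol
Product: 7 3,5-dimethoxy-4-(3-methylbut-2-enyl)-2-(tosylmethyl)phenol
Conditions: aq. CH2O (1.1 equiv), sodium p-toluenesulfinate (1.5 equiv), HCO2H/H2O, rt
Reagents that add atoms: formaldehyde, C=O; sodium p-toluenesulfinate, Cc1ccc(cc1)S(=O)[O-].[Na+]
Why: In this acid-promoted three-component Mannich-type condensation the phenol is hydroxymethylated at one of its two equivalent free ortho positions (the para position is blocked, so one regioisomer is possible), and the sulfinate captures the resulting benzylic cation at sulfur to give a sulfone that is less reactive towards a second substitution.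

**Ring B branch**

Step 5
Reactants: 8 2,4-dihydroxyphenylacetic acid
Product: 9 allyl 2-(2,4-dihydroxyphenyl)acetate
Conditions: allyl bromide, KHCO3, DMF, rt
Reagents that add atoms: allyl bromide, C=CCBr
Why: Hydrogencarbonate deprotonates only the carboxylic acid, so the carboxylate is alkylated (SN2 esterification) while both phenols stay free, and the allyl ester is chosen because it can later be removed without exposing the aryl silyl ether to hydroxide.

Step 6
Reactants: 9 allyl 2-(2,4-dihydroxyphenyl)acetate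
Product: 10 allyl 2-[2-hydroxy-4-(triisopropylsilyloxy)phenyl]acetate
Conditions: TIPSCl (1.05 equiv), imidazole, CH2Cl2, 0 °C
Reagents that add atoms: triisopropylsilyl chloride, CC(C)[Si](Cl)(C(C)C)C(C)C
Why: The hydroxyl para to the side chain is the less hindered one, so one equivalent of the bulky silyl chloride should silylate it selectively (regioselective silyl ether formation).

Step 7
Reactants: 10 allyl 2-[2-hydroxy-4-(triisopropylsilyloxy)phenyl]acetate; 11 3-chloro-3-methylbut-1-yne
Product: 12 allyl 2-[2-(2-methylbut-3-yn-2-yloxy)-4-(triisopropylsilyloxy)phenyl]acetate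
Conditions: DBU, CuCl2·2H2O (1 mol%), MeCN, 0 °C
Reagents that add atoms: none
Why: Copper-catalysed O-propargylation of a phenol with a tertiary propargylic chloride and DBU is the standard entry to aryl 1,1-dimethylpropargyl ethers and runs at 0 °C, where the ester and silyl ether are untouched.

Step 8
Reactants: 12 allyl 2-[2-(2-methylbut-3-yn-2-yloxy)-4-(triisopropylsilyloxy)phenyl]acetate
Product: 15 allyl 2-[2,2-dimethyl-5-(triisopropylsilyloxy)-2H-chromen-8-yl]acetate, via allenylphenol 13 (not isolated), via vinyl quinone methide 14 (not isolated)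
Conditions: o-xylene, 140 °C
Reagents that add atoms: none
Why: The aromatic propargyl Claisen rearrangement can only reach the free ortho carbon between the two oxygens, and tautomerisation, 1,5-hydrogen shift and 6π oxa-electrocyclisation then deliver the 2,2-dimethylchromene.

Step 9
Reactants: 15 allyl 2-[2,2-dimethyl-5-(triisopropylsilyloxy)-2H-chromen-8-yl]acetate
Product: 16 2-[2,2-dimethyl-5-(triisopropylsilyloxy)-2H-chromen-8-yl]acetic acid
Conditions: Pd(PPh3)4 (3 mol%), morpholine, THF, rt
Reagents that add atoms: none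
Why: The zerovalent palladium complex ionises the allyl ester to a π-allyl species that morpholine captures (palladium-catalysed deallylation), which leaves the aryl silyl ether and the chromene alone.

**Union and completion**

Step 10
Reactants: 16 2-[2,2-dimethyl-5-(triisopropylsilyloxy)-2H-chromen-8-yl]acetic acid; 7 3,5-dimethoxy-4-(3-methylbut-2-enyl)-2-(tosylmethyl)phenol
Product: 19 (3R)-3-[2,2-dimethyl-5-(triisopropylsilyloxy)-2H-chromen-8-yl]-5,7-dimethoxy-6-(3-methylbut-2-enyl)chroman-2-one, via mixed pivalic anhydride 17 (not isolated), via ortho-quinone methide 18 (not isolated)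
Conditions: 16 (1.3 equiv), t-BuCOCl, iPr2NEt, CH2Cl2, 0 °C; then 7, (2S,3R)-HyperBTM (10 mol%), Cs2CO3, 0 °C; cold filtration through silica
Reagents that add atoms: none
Why: Pivaloyl chloride converts 16 into anhydride 17, which acylates the isothiourea, and deprotonation gives the (Z)-acyl ammonium enolate held coplanar with the catalyst by the 1,5 sulfur–oxygen contact, while Cs2CO3 removes the phenol proton of 7 so that p-toluenesulfinate leaves and methide 18 forms. The enolate carbon adds to the exocyclic CH2 of 18 (Michael addition, C3–C4) with rearomatisation of ring A, and the phenoxide then closes ring C by 6-exo-trig attack on the acyl ammonium carbonyl (O1–C2), which releases the catalyst. The closest known reaction type is the Lewis-base-catalysed formal [4+2] annulation of ammonium or azolium enolates with ortho-quinone methides generated in situ, which gives 3,4-dihydrocoumarins. C3 is set by the catalyst, whose pseudoaxial phenyl group beside the acylated nitrogen shields one enolate face so that 18 approaches from the other, predicted to give (3R). Only enantiofacial selectivity at the enolate is needed because the methide terminus is an unsubstituted CH2; the aryl group fixes the Z enolate geometry, the two methoxy groups make 18 long-lived enough to be intercepted, and the symmetric origin of 7 allows one regiochemistry. The lactone can enolise at C3 under base, so it is filtered cold and reduced at once.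

Step 11
Reactants: 19 (3R)-3-[2,2-dimethyl-5-(triisopropylsilyloxy)-2H-chromen-8-yl]-5,7-dimethoxy-6-(3-methylbut-2-enyl)chroman-2-one
Product: 20 2-{(2R)-2-[2,2-dimethyl-5-(triisopropylsilyloxy)-2H-chromen-8-yl]-3-hydroxypropyl}-3,5-dimethoxy-4-(3-methylbut-2-enyl)phenol
Conditions: LiBH4, THF, 0 °C
Reagents that add atoms: none
Why: Hydride reduction of the activated aryl lactone to the primary alcohol, with release of the ring A phenol, should be faster than enolisation at C3, and no other group in the molecule is reducible by LiBH4.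

Step 12
Reactants: 20 2-{(2R)-2-[2,2-dimethyl-5-(triisopropylsilyloxy)-2H-chromen-8-yl]-3-hydroxypropyl}-3,5-dimethoxy-4-(3-methylbut-2-enyl)phenol
Product: 21 {8-[(3R)-5,7-dimethoxy-6-(3-methylbut-2-enyl)chroman-3-yl]-2,2-dimethyl-2H-chromen-5-yl}oxytriisopropylsilane
Conditions: PPh3, DIAD, THF, 0 °C to rt
Reagents that add atoms: none
Why: In this intramolecular Mitsunobu etherification the only free phenol displaces the activated primary alcohol in a 6-exo-tet closure of ring C (O1–C2), a process that does not involve the C3 stereocentre.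

Step 13
Reactants: 21 {8-[(3R)-5,7-dimethoxy-6-(3-methylbut-2-enyl)chroman-3-yl]-2,2-dimethyl-2H-chromen-5-yl}oxytriisopropylsilane
Product: 22 Kanzonol I
Conditions: Bu4NF, AcOH, THF, 0 °C to rt
Reagents that add atoms: none
Why: Buffered fluoride desilylation frees the ring B phenol without touching the chromene, the prenyl alkene or the stereocentre.

**Compound list**

1 | 3,5-dimethoxyphenol | COc1cc(O)cc(OC)c1 | starting material
2 | (3,5-dimethoxyphenoxy)triisopropylsilane | COc1cc(O[Si](C(C)C)(C(C)C)C(C)C)cc(OC)c1 | intermediate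
3 | prenyl bromide (1-bromo-3-methylbut-2-ene) | CC(C)=CCBr | starting material
4 | 2,6-dimethoxy-4-(triisopropylsilyloxy)phenyllithium | COc1cc(O[Si](C(C)C)(C(C)C)C(C)C)cc(OC)c1[Li] | intermediate
5 | [3,5-dimethoxy-4-(3-methylbut-2-enyl)phenoxy]triisopropylsilane | COc1cc(O[Si](C(C)C)(C(C)C)C(C)C)cc(OC)c1CC=C(C)C | intermediate
6 | 3,5-dimethoxy-4-(3-methylbut-2-enyl)phenol | COc1cc(O)cc(OC)c1CC=C(C)C | intermediate
7 | 3,5-dimethoxy-4-(3-methylbut-2-enyl)-2-(tosylmethyl)phenol | COc1cc(O)c(CS(=O)(=O)c2ccc(C)cc2)c(OC)c1CC=C(C)C | intermediate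
8 | 2,4-dihydroxyphenylacetic acid | OC(=O)Cc1ccc(O)cc1O | starting material
9 | allyl 2-(2,4-dihydroxyphenyl)acetate | C=CCOC(=O)Cc1ccc(O)cc1O | intermediate
10 | allyl 2-[2-hydroxy-4-(triisopropylsilyloxy)phenyl]acetate | C=CCOC(=O)Cc1ccc(O[Si](C(C)C)(C(C)C)C(C)C)cc1O | intermediate
11 | 3-chloro-3-methylbut-1-yne | CC(C)(Cl)C#C | starting material
12 | allyl 2-[2-(2-methylbut-3-yn-2-yloxy)-4-(triisopropylsilyloxy)phenyl]acetate | C=CCOC(=O)Cc1ccc(O[Si](C(C)C)(C(C)C)C(C)C)cc1OC(C)(C)C#C | intermediate
13 | allyl 2-[2-hydroxy-3-(3-methylbuta-1,2-dienyl)-4-(triisopropylsilyloxy)phenyl]acetate (allenylphenol) | C=CCOC(=O)Cc1ccc(O[Si](C(C)C)(C(C)C)C(C)C)c(C=C=C(C)C)c1O | intermediate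
14 | allyl 2-[5-(3-methylbut-2-enylidene)-6-oxo-4-(triisopropylsilyloxy)cyclohexa-1,3-dienyl]acetate (vinyl ortho-quinone methide) | C=CCOC(=O)CC1=CC=C(O[Si](C(C)C)(C(C)C)C(C)C)C(=CC=C(C)C)C1=O | intermediate
15 | allyl 2-[2,2-dimethyl-5-(triisopropylsilyloxy)-2H-chromen-8-yl]acetate | C=CCOC(=O)Cc1ccc(O[Si](C(C)C)(C(C)C)C(C)C)c2c1OC(C)(C)C=C2 | intermediate
16 | 2-[2,2-dimethyl-5-(triisopropylsilyloxy)-2H-chromen-8-yl]acetic acid | OC(=O)Cc1ccc(O[Si](C(C)C)(C(C)C)C(C)C)c2c1OC(C)(C)C=C2 | intermediate
17 | 2-[2,2-dimethyl-5-(triisopropylsilyloxy)-2H-chromen-8-yl]acetic pivalic anhydride | CC(C)(C)C(=O)OC(=O)Cc1ccc(O[Si](C(C)C)(C(C)C)C(C)C)c2c1OC(C)(C)C=C2 | intermediate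
18 | 3,5-dimethoxy-4-(3-methylbut-2-enyl)-6-methylidenecyclohexa-2,4-dien-1-one (ortho-quinone methide) | COC1=CC(=O)C(=C)C(OC)=C1CC=C(C)C | intermediate
19 | (3R)-3-[2,2-dimethyl-5-(triisopropylsilyloxy)-2H-chromen-8-yl]-5,7-dimethoxy-6-(3-methylbut-2-enyl)chroman-2-one | COc1cc2c(c(OC)c1CC=C(C)C)C[C@H](c1ccc(O[Si](C(C)C)(C(C)C)C(C)C)c3c1OC(C)(C)C=C3)C(=O)O2 | intermediate
20 | 2-{(2R)-2-[2,2-dimethyl-5-(triisopropylsilyloxy)-2H-chromen-8-yl]-3-hydroxypropyl}-3,5-dimethoxy-4-(3-methylbut-2-enyl)phenol | COc1cc(O)c(c(OC)c1CC=C(C)C)C[C@H](c1ccc(O[Si](C(C)C)(C(C)C)C(C)C)c2c1OC(C)(C)C=C2)CO | intermediate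
21 | {8-[(3R)-5,7-dimethoxy-6-(3-methylbut-2-enyl)chroman-3-yl]-2,2-dimethyl-2H-chromen-5-yl}oxytriisopropylsilane | COc1cc2c(c(OC)c1CC=C(C)C)C[C@H](c1ccc(O[Si](C(C)C)(C(C)C)C(C)C)c3c1OC(C)(C)C=C3)CO2 | intermediate
22 | Kanzonol I, 8-[(3R)-5,7-dimethoxy-6-(3-methylbut-2-enyl)chroman-3-yl]-2,2-dimethyl-2H-chromen-5-ol | COc1cc2c(c(OC)c1CC=C(C)C)C[C@H](c1ccc(O)c3c1OC(C)(C)C=C3)CO2 | target

**Step count and risk**

Total: 13 steps. Longest linear sequence: 9 steps (8 to 22, steps 5 to 13); the ring A branch (1 to 7, steps 1 to 4) joins in step 10.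

Steps most likely to fail:

1. Step 10. Facial discrimination at the enolate may be poor, the C3 configuration may erode by base-mediated enolisation of the lactone, or the methide may be consumed by self-condensation. The fallback sets C3 by auxiliary-controlled alkylation and keeps the ring A phenol protected so that no lactone forms. It sets out from acid 16 and phenol 6 and comes back to the route at diol 20.
   - Acid 16 would be activated as anhydride 17 (t-BuCOCl, Et3N, THF, −20 °C) and treated with the lithium salt of (R)-4-benzyloxazolidin-2-one to give the imide (4R)-4-benzyl-3-{[2,2-dimethyl-5-(triisopropylsilyloxy)-2H-chromen-8-yl]acetyl}oxazolidin-2-one F1.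
   - Phenol 6 would be ortho-formylated (MgCl2, Et3N, paraformaldehyde, MeCN, reflux) to 6-hydroxy-2,4-dimethoxy-3-prenylbenzaldehyde F2.
   - O-Allylation (allyl bromide, K2CO3, acetone) would give 6-allyloxy-2,4-dimethoxy-3-prenylbenzaldehyde F3, and reduction (NaBH4, MeOH, 0 °C) would give (6-allyloxy-2,4-dimethoxy-3-prenylphenyl)methanol F4.
   - An Appel reaction (CBr4, PPh3, CH2Cl2, 0 °C) would give 1-allyloxy-2-(bromomethyl)-3,5-dimethoxy-4-prenylbenzene F5, to be used at once.
   - The sodium enolate of F1 (NaN(SiMe3)2, THF, −78 °C) should be alkylated by F5 on the face away from the benzyl group of the auxiliary, giving (4R)-4-benzyl-3-[(2R)-3-(6-allyloxy-2,4-dimethoxy-3-prenylphenyl)-2-[2,2-dimethyl-5-(triisopropylsilyloxy)-2H-chromen-8-yl]propanoyl]oxazolidin-2-one F6.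
   - LiBH4 (THF, MeOH, 0 °C) would remove the auxiliary reductively to give (2R)-3-(6-allyloxy-2,4-dimethoxy-3-prenylphenyl)-2-[2,2-dimethyl-5-(triisopropylsilyloxy)-2H-chromen-8-yl]propan-1-ol F7.
   - Pd(PPh3)4 with morpholine would cleave the allyl ether to give 20.

2. Step 4. The benzylic cation may react with a second molecule of phenol to give a methylene-bridged dimer, or the acid may hydrate the prenyl group. The fallback avoids acid; it sets out from phenol 6 and comes back at sulfone 7. A Mannich reaction (aqueous Me2NH, aqueous CH2O, EtOH, rt) would give 2-[(dimethylamino)methyl]-3,5-dimethoxy-4-prenylphenol F8. MeI in THF would quaternise it to [2-hydroxy-4,6-dimethoxy-5-prenylbenzyl]trimethylammonium iodide F9. Sodium p-toluenesulfinate with NaHCO3 in DMF (rt to 50 °C) would then expel trimethylamine and add at the methide carbon to give 7.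

3. Step 6. Silylation may fail to discriminate the two phenolic hydroxyls (silylation at O2 or at both), or the 2-hydroxy ester may lactonise. The fallback differentiates the hydroxyls by ring formation; it sets out from acid 8 and comes back at silyl ether 10. Acid-catalysed lactonisation (TsOH, toluene, reflux with removal of water) would give 6-hydroxybenzofuran-2(3H)-one F10, in which O2 is tied up. Silylation of the only free hydroxyl (TIPSCl, imidazole, CH2Cl2) would give 6-(triisopropylsilyloxy)benzofuran-2(3H)-one F11. Opening of the strained aryl lactone with allyl alcohol and Et3N at rt would give 10.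

**Further compounds**

F1 | step 10 | (4R)-4-benzyl-3-{[2,2-dimethyl-5-(triisopropylsilyloxy)-2H-chromen-8-yl]acetyl}oxazolidin-2-one | O=C(Cc1ccc(O[Si](C(C)C)(C(C)C)C(C)C)c2c1OC(C)(C)C=C2)N1[C@H](Cc2ccccc2)COC1=O
F2 | step 10 | 6-hydroxy-2,4-dimethoxy-3-(3-methylbut-2-enyl)benzaldehyde | COc1cc(O)c(C=O)c(OC)c1CC=C(C)C
F3 | step 10 | 6-allyloxy-2,4-dimethoxy-3-(3-methylbut-2-enyl)benzaldehyde | COc1cc(OCC=C)c(C=O)c(OC)c1CC=C(C)C
F4 | step 10 | [6-allyloxy-2,4-dimethoxy-3-(3-methylbut-2-enyl)phenyl]methanol | COc1cc(OCC=C)c(CO)c(OC)c1CC=C(C)C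
F5 | step 10 | 1-allyloxy-2-(bromomethyl)-3,5-dimethoxy-4-(3-methylbut-2-enyl)benzene | COc1cc(OCC=C)c(CBr)c(OC)c1CC=C(C)C
F6 | step 10 | (4R)-4-benzyl-3-[(2R)-3-[6-allyloxy-2,4-dimethoxy-3-(3-methylbut-2-enyl)phenyl]-2-[2,2-dimethyl-5-(triisopropylsilyloxy)-2H-chromen-8-yl]propanoyl]oxazolidin-2-one | COc1cc(OCC=C)c(c(OC)c1CC=C(C)C)C[C@H](c1ccc(O[Si](C(C)C)(C(C)C)C(C)C)c2c1OC(C)(C)C=C2)C(=O)N1[C@H](Cc2ccccc2)COC1=O
F7 | step 10 | (2R)-3-[6-allyloxy-2,4-dimethoxy-3-(3-methylbut-2-enyl)phenyl]-2-[2,2-dimethyl-5-(triisopropylsilyloxy)-2H-chromen-8-yl]propan-1-ol | COc1cc(OCC=C)c(c(OC)c1CC=C(C)C)C[C@H](c1ccc(O[Si](C(C)C)(C(C)C)C(C)C)c2c1OC(C)(C)C=C2)CO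
F8 | step 4 | 2-[(dimethylamino)methyl]-3,5-dimethoxy-4-(3-methylbut-2-enyl)phenol | COc1cc(O)c(CN(C)C)c(OC)c1CC=C(C)C
F9 | step 4 | [2-hydroxy-4,6-dimethoxy-5-(3-methylbut-2-enyl)benzyl]trimethylammonium iodide | COc1cc(O)c(C[N+](C)(C)C)c(OC)c1CC=C(C)C.[I-]
F10 | step 6 | 6-hydroxybenzofuran-2(3H)-one | O=C1Cc2ccc(O)cc2O1
F11 | step 6 | 6-(triisopropylsilyloxy)benzofuran-2(3H)-one | O=C1Cc2ccc(O[Si](C(C)C)(C(C)C)C(C)C)cc2O1
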